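**Plan**
- Retrosynthesis: the C6 tert-butyl and C7 methoxymethyl ethers come off last. Before that the exocyclic C3=CHPh bond is cut (Knoevenagel) and the lactone C2=O is traced back to the C2–H of a benzofuran (C–H borylation, then oxidation).
- Ring A is then cut at C4–C5, C6–C7 and C7–C7a. On ring A the C4 methoxy and the C7 oxygen are para and C7a carries the ring oxygen O1. That is the pattern left by a methoxycarbene carbon (C4), an inserted CO (C7) and the C2=C3 edge of a 3-furyl group (C7a, C3a), with C5 and C6 from a push–pull alkoxy ynone.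
- Forward: the furan ring is bought. The chromium carbene complex (one step) and the ynone (two steps) are made separately, ring A is closed by Dötz benzannulation, the furan ring is oxidised to the lactone ring, the benzylidene is attached and the two ethers are cleaved.
- Stereochemistry: there is no stereocentre. The Z benzylidene (phenyl cis to the lactone carbonyl) is set under thermodynamic control in the condensation, because the C4 methoxy group disfavours the E isomer.

Key step: step 4

Remark: tert-butoxyethyne 8 is taken as a purchasable reagent, and the Z alkene is assumed to be the thermodynamic isomer because the C4 methoxy group crowds the other side of the double bond.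

**Route**

Step 1
Reactants: 1 3-bromofuran; 2 hexacarbonylchromium, Cr(CO)6
Product: 5 pentacarbonyl[(furan-3-yl)(methoxy)methylidene]chromium, via furan-3-yllithium 3 (not isolated), via lithium acylchromate 4 (not isolated)
Conditions: n-BuLi, Et2O, −78 °C; Cr(CO)6, −78 °C → rt; then Me3OBF4, CH2Cl2, 0 °C
Reagents that add atoms: trimethyloxonium tetrafluoroborate, C[O+](C)C.F[B-](F)(F)F
Why: Bromine–lithium exchange at −78 °C should give the 3-lithiofuran without migration to C2, its addition to a CO ligand gives the acylchromate, and O-methylation with the oxonium salt completes a standard Fischer carbene complex synthesis.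

Step 2
Reactants: 6 3-phenylpropanoyl chloride
Product: 7 N-methoxy-N-methyl-3-phenylpropanamide
Conditions: MeNH(OMe)·HCl, K2CO3 (excess), EtOAc/H2O, 0 °C → rt
Reagents that add atoms: N,O-dimethylhydroxylamine hydrochloride, CNOC.Cl
Why: Schotten–Baumann acylation of the amine should give the Weinreb amide, which in the next step stops acetylide addition at the ketone stage.

Step 3
Reactants: 8 tert-butoxyethyne; 7 N-methoxy-N-methyl-3-phenylpropanamide
Product: 11 1-tert-butoxy-5-phenylpent-1-yn-3-one, via lithium tert-butoxyacetylide 9 (not isolated), via tetrahedral lithium adduct 10 (not isolated)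
Conditions: n-BuLi, THF, −78 °C; then 7, −78 → −20 °C; AcOH, −78 °C, cold pH 7 buffer work-up
Reagents that add atoms: none
Why: In this Weinreb ketone synthesis the chelated tetrahedral adduct should persist until the cold acidic quench, so no second acetylide adds, and protonating the released N,O-dimethylhydroxylamine at low temperature keeps it from adding to the push–pull ynone.

Step 4
Reactants: 5 pentacarbonyl[(furan-3-yl)(methoxy)methylidene]chromium; 11 1-tert-butoxy-5-phenylpent-1-yn-3-one
Product: 13 1-(6-tert-butoxy-7-hydroxy-4-methoxybenzofuran-5-yl)-3-phenylpropan-1-one, via Cr(CO)3 arene complex 12 (not isolated)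
Conditions: THF (degassed), 50 °C; then air, Et2O, rt
Reagents that add atoms: none
Why: Heating 5 expels one cis CO, the ynone 11 inserts into the Cr=C bond to give a vinylcarbene whose metal-bound carbon carries the tert-butoxy group, CO then inserts to a chromium-bound vinylketene, and 6π electrocyclisation onto the furan followed by enolisation gives the phenol as its Cr(CO)3 complex 12, which air demetallates to 13. This is a Dötz benzannulation, closest in kind to the known annulations of furyl(methoxy)carbene chromium complexes with alkynes, including alkoxy alkynyl ketones, that give 4-methoxy-7-hydroxybenzofurans. Ring A closes by disrotatory six-electron electrocyclisation of the furyl-dienylketene, a formal [3+2+1] assembly that makes C4–C5, C6–C7 and C7–C7a and is made irreversible by aromatisation. No stereocentre is formed. The step needs regioselective insertion, secured by the push–pull polarisation of 11, whose acyl-bearing carbon is the nucleophilic alkyne terminus and bonds to the electrophilic carbene carbon (ketone at C5, tert-butoxy at C6), and it needs closure at furan C2, secured because only the C2=C3 π bond of the 3-furyl group is conjugated into the dienylketene. The carbene carbon arrives as C4–OMe and the inserted CO as the free C7–OH, so the para oxygen pair is differentiated without a protecting-group step, and 50 °C in THF is chosen to limit retro-ene loss of isobutene from the tert-butyl ynol ether.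

Step 5
Reactants: 13 1-(6-tert-butoxy-7-hydroxy-4-methoxybenzofuran-5-yl)-3-phenylpropan-1-one
Product: 14 1-[6-tert-butoxy-4-methoxy-7-(methoxymethoxy)benzofuran-5-yl]-3-phenylpropan-1-one
Conditions: MOMCl, i-Pr2NEt, CH2Cl2, 0 °C → rt
Reagents that add atoms: chloromethyl methyl ether, COCCl
Why: O-alkylation of the phenol masks the oxidation-prone para-methoxyphenol through the borylation, peroxide and amine steps as an acetal that later leaves together with the tert-butyl group in one acid treatment.

Step 6
Reactants: 14 1-[6-tert-butoxy-4-methoxy-7-(methoxymethoxy)benzofuran-5-yl]-3-phenylpropan-1-one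
Product: 16 6-tert-butoxy-4-methoxy-7-(methoxymethoxy)-5-(3-phenylpropanoyl)benzofuran-2(3H)-one, via C2 pinacol boronate 15 (not isolated)
Conditions: [Ir(OMe)(cod)]2 (1.5 mol%), 4,4′-di-tert-butyl-2,2′-bipyridine (3 mol%), B2pin2 (0.7 equiv), THF, rt; then 30% aq. H2O2, NaHCO3, 0 °C → rt
Reagents that add atoms: hydrogen peroxide, OO
Why: Iridium-catalysed C–H borylation should pick the furan C2–H, the only heteroaryl C–H next to oxygen in a molecule whose ring A is fully substituted and whose phenyl C–H bonds react only on heating, and peroxide oxidation of the C–B bond gives the 2-hydroxybenzofuran, which tautomerises to the benzofuran-2(3H)-one.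

Step 7
Reactants: 16 6-tert-butoxy-4-methoxy-7-(methoxymethoxy)-5-(3-phenylpropanoyl)benzofuran-2(3H)-one; 17 benzaldehyde
Product: 18 (Z)-3-benzylidene-6-tert-butoxy-4-methoxy-7-(methoxymethoxy)-5-(3-phenylpropanoyl)benzofuran-2(3H)-one
Conditions: piperidine (10 mol%), AcOH (10 mol%), toluene, 4 Å MS, 60 °C
Reagents that add atoms: none
Why: Knoevenagel condensation at the lactone C3–H2, which is far more acidic than the hindered ketone α-CH2, runs under reversible amine catalysis, so the alkene should settle in the Z geometry with the phenyl group on the lactone-carbonyl side and away from the C4 methoxy group.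

Step 8
Reactants: 18 (Z)-3-benzylidene-6-tert-butoxy-4-methoxy-7-(methoxymethoxy)-5-(3-phenylpropanoyl)benzofuran-2(3H)-one
Product: 19 (Z)-3-benzylidene-6,7-dihydroxy-4-methoxy-5-(3-phenylpropanoyl)benzofuran-2(3H)-one
Conditions: TFA/CH2Cl2 (1:4), 0 °C → rt; aqueous work-up
Reagents that add atoms: none
Why: Acidolysis should cleave the aryl tert-butyl ether through the tert-butyl cation and the methoxymethyl acetal through its oxocarbenium ion, while the methyl ether, lactone, ketone and the thermodynamically preferred Z alkene are untouched.

**Compound list**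

1 | 3-bromofuran | Brc1ccoc1 | starting material
2 | hexacarbonylchromium, Cr(CO)6 | O=C=[Cr](=C=O)(=C=O)(=C=O)(=C=O)=C=O | starting material
3 | furan-3-yllithium | [Li]c1ccoc1 | intermediate
4 | lithium pentacarbonyl[(furan-3-yl)(oxido)methylidene]chromate (acylchromate) | [Li+].[O-]C(c1ccoc1)=[Cr](=C=O)(=C=O)(=C=O)(=C=O)=C=O | intermediate
5 | pentacarbonyl[(furan-3-yl)(methoxy)methylidene]chromium | COC(c1ccoc1)=[Cr](=C=O)(=C=O)(=C=O)(=C=O)=C=O | intermediate
6 | 3-phenylpropanoyl chloride | O=C(Cl)CCc1ccccc1 | starting material
7 | N-methoxy-N-methyl-3-phenylpropanamide | CON(C)C(=O)CCc1ccccc1 | intermediate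
8 | tert-butoxyethyne | C#COC(C)(C)C | starting material
9 | lithium tert-butoxyacetylide | [Li]C#COC(C)(C)C | intermediate
10 | lithium 1-tert-butoxy-3-[methoxy(methyl)amino]-5-phenylpent-1-yn-3-olate (tetrahedral adduct) | CON(C)C([O-])(C#COC(C)(C)C)CCc1ccccc1.[Li+] | intermediate
11 | 1-tert-butoxy-5-phenylpent-1-yn-3-one | CC(C)(C)OC#CC(=O)CCc1ccccc1 | intermediate
12 | tricarbonylchromium complex of 13 (Cr bound η6 to ring A, written as arene plus Cr(CO)3 fragment) | COc1c(C(=O)CCc2ccccc2)c(OC(C)(C)C)c(O)c2occc12.O=C=[Cr](=C=O)=C=O | intermediate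
13 | 1-(6-tert-butoxy-7-hydroxy-4-methoxybenzofuran-5-yl)-3-phenylpropan-1-one | COc1c(C(=O)CCc2ccccc2)c(OC(C)(C)C)c(O)c2occc12 | intermediate
14 | 1-[6-tert-butoxy-4-methoxy-7-(methoxymethoxy)benzofuran-5-yl]-3-phenylpropan-1-one | COc1c(C(=O)CCc2ccccc2)c(OC(C)(C)C)c(OCOC)c2occc12 | intermediate
15 | 1-[6-tert-butoxy-4-methoxy-7-(methoxymethoxy)-2-(4,4,5,5-tetramethyl-1,3,2-dioxaborolan-2-yl)benzofuran-5-yl]-3-phenylpropan-1-one | COc1c(C(=O)CCc2ccccc2)c(OC(C)(C)C)c(OCOC)c2oc(B3OC(C)(C)C(C)(C)O3)cc12 | intermediate
16 | 6-tert-butoxy-4-methoxy-7-(methoxymethoxy)-5-(3-phenylpropanoyl)benzofuran-2(3H)-one | COc1c(C(=O)CCc2ccccc2)c(OC(C)(C)C)c(OCOC)c2c1CC(=O)O2 | intermediate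
17 | benzaldehyde | O=Cc1ccccc1 | starting material
18 | (Z)-3-benzylidene-6-tert-butoxy-4-methoxy-7-(methoxymethoxy)-5-(3-phenylpropanoyl)benzofuran-2(3H)-one | COc1c(C(=O)CCc2ccccc2)c(OC(C)(C)C)c(OCOC)c2c1/C(=C/c1ccccc1)C(=O)O2 | intermediate
19 | (Z)-3-benzylidene-6,7-dihydroxy-4-methoxy-5-(3-phenylpropanoyl)benzofuran-2(3H)-one | COc1c(C(=O)CCc2ccccc2)c(O)c(O)c2c1/C(=C/c1ccccc1)C(=O)O2 | target

**Step count and risks**

Total step count: 8. Longest linear sequence: 7 steps (6 → 7 → 11 → 13 → 14 → 16 → 18 → 19).

Steps most likely to fail:

1. Step 4. The tert-butyl ynol ether may shed isobutene before it inserts. The acyl-deactivated alkyne may insert slowly or in the wrong orientation, or the ketone oxygen may capture the vinylketene before electrocyclisation.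
 Fallback: ring formation and acyl introduction are separated. Setting out from 5 and 8, a Dötz benzannulation with the terminal ynol ether 8 itself (THF, 45 °C, then air) would give, through the tricarbonylchromium arene complex F1, 6-tert-butoxy-4-methoxybenzofuran-7-ol F2. Here steric and electronic preferences both place the alkoxy group next to the new hydroxyl. MOMCl and i-Pr2NEt would give 6-tert-butoxy-4-methoxy-7-(methoxymethoxy)benzofuran F3. NBS in MeCN at 0 °C should brominate C5, the only free position of ring A and the one flanked by two alkoxy groups, to give 5-bromo-6-tert-butoxy-4-methoxy-7-(methoxymethoxy)benzofuran F4. Bromine–lithium exchange (n-BuLi, THF, −78 °C) would give the C5 aryllithium F5, and its addition to Weinreb amide 7 through the tetrahedral lithium adduct F6 comes back to the route at 14.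

2. Step 6. Borylation may spill over to the phenyl C–H bonds, the pinacolborane formed may reduce the ketone, and the lactone may over-oxidise or ring-open during the peroxide stage.
 Fallback: the C2 oxygen is introduced by electrophilic chemistry on the enol-ether double bond. Setting out from 14, NBS in THF/H2O at 0 °C would give the bromohydrin lactol 1-[3-bromo-6-tert-butoxy-2-hydroxy-4-methoxy-7-(methoxymethoxy)-2,3-dihydrobenzofuran-5-yl]-3-phenylpropan-1-one F7, with water adding at C2 through the oxocarbenium ion. Oxidation of the lactol (TEMPO, PhI(OAc)2, CH2Cl2) would give 3-bromo-6-tert-butoxy-4-methoxy-7-(methoxymethoxy)-5-(3-phenylpropanoyl)benzofuran-2(3H)-one F8. Reductive debromination (Zn, AcOH/THF, rt) comes back to the route at 16.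

3. Step 7. The alkene geometry may not equilibrate fully, the amine catalyst may open the aryl lactone, or a second lactone molecule may add in conjugate fashion to the benzylidene product.
 Fallback: the order is reversed and the condensation is run under acid. Setting out from 16, TFA/CH2Cl2 would remove both ethers to give 6,7-dihydroxy-4-methoxy-5-(3-phenylpropanoyl)benzofuran-2(3H)-one F9. Acid-catalysed condensation with 17 (HCl, AcOH, 60 °C) proceeds through the lactone enol, needs no amine and equilibrates the alkene, and comes back to the route at 19.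

Further compounds
F1 | step 4 | tricarbonylchromium complex of F2 (Cr bound η6 to ring A, not isolated) | COc1cc(OC(C)(C)C)c(O)c2occc12.O=C=[Cr](=C=O)=C=O
F2 | step 4 | 6-tert-butoxy-4-methoxybenzofuran-7-ol | COc1cc(OC(C)(C)C)c(O)c2occc12
F3 | step 4 | 6-tert-butoxy-4-methoxy-7-(methoxymethoxy)benzofuran | COc1cc(OC(C)(C)C)c(OCOC)c2occc12
F4 | step 4 | 5-bromo-6-tert-butoxy-4-methoxy-7-(methoxymethoxy)benzofuran | COc1c(Br)c(OC(C)(C)C)c(OCOC)c2occc12
F5 | step 4 | [6-tert-butoxy-4-methoxy-7-(methoxymethoxy)benzofuran-5-yl]lithium (not isolated) | [Li]c1c(OC)c2ccoc2c(OCOC)c1OC(C)(C)C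
F6 | step 4 | lithium tetrahedral adduct of F5 with 7 (not isolated) | CON(C)C([O-])(CCc1ccccc1)c1c(OC)c2ccoc2c(OCOC)c1OC(C)(C)C.[Li+]
F7 | step 6 | 1-[3-bromo-6-tert-butoxy-2-hydroxy-4-methoxy-7-(methoxymethoxy)-2,3-dihydrobenzofuran-5-yl]-3-phenylpropan-1-one (mixture of diastereomers) | COc1c(C(=O)CCc2ccccc2)c(OC(C)(C)C)c(OCOC)c2c1C(Br)C(O)O2
F8 | step 6 | 3-bromo-6-tert-butoxy-4-methoxy-7-(methoxymethoxy)-5-(3-phenylpropanoyl)benzofuran-2(3H)-one (racemic) | COc1c(C(=O)CCc2ccccc2)c(OC(C)(C)C)c(OCOC)c2c1C(Br)C(=O)O2
F9 | step 7 | 6,7-dihydroxy-4-methoxy-5-(3-phenylpropanoyl)benzofuran-2(3H)-one | COc1c(C(=O)CCc2ccccc2)c(O)c(O)c2c1CC(=O)O2
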